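**Strategy.** The route cuts the cycloheptene ring at C9–C10 and C6–C7 (daucane numbering), the two bonds that flank the C7–C8(CH3)=C9 unit. The feature exploited is the homoallylic carbinol C6(O)–C7–C8=C9 of the seven-membered ring, the retron of an allylboration. In the key step 3-diazo-2-methylprop-1-ene inserts into the C10–B bond of a cyclopentylmethylboronic acid (1,2-boronate shift). The α-branched allylboronic acid so formed allylates the C6 aldehyde on the neighbouring ring carbon. This closes the trans-fused seven-membered ring, places the C8=C9 alkene and sets C6. The precursor is a cyclopentane with CH2B(OH)2 on quaternary C1 and CHO on C5, trans to each other.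

Key step: step 10

Remark: atoms carry the daucane number they end up with (C1 methyl-bearing ring-fusion carbon, C2 CH–O, C3 CH2, C4 isopropyl carbinol carbon, C5 ring-fusion CH, C6 CH–O, C7 CH2, C8 =C(CH3), C9 =CH, C10 CH2); β is the face of the C1 methyl group, α the face of H5.

Step 1
Reactants: 1 (R)-4-[(tert-butyldimethylsilyl)oxy]cyclopent-2-en-1-one; 2 isopropylmagnesium chloride
Product: 3 (1R,4R)-4-[(tert-butyldimethylsilyl)oxy]-1-(propan-2-yl)cyclopent-2-en-1-ol (hydroxyl cis to the silyloxy group)
Conditions: iPrMgCl, LaCl3·2LiCl, THF, −78 → 0 °C; then H2O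
Reagents that add atoms: isopropylmagnesium chloride 2, CC(C)[Mg]Cl
Why: Lanthanum-promoted 1,2-addition of the Grignard reagent should occur on the enone face opposite the silyl ether (1,3-induction), which sets the tertiary carbinol (future C4); the minor diastereomer is removed by chromatography, so the later loss of the silyloxy centre cannot erode enantiopurity.

Step 2
Reactants: 3 (1R,4R)-4-[(tert-butyldimethylsilyl)oxy]-1-(propan-2-yl)cyclopent-2-en-1-ol
Product: 4 (1R,4R)-1-(propan-2-yl)cyclopent-2-ene-1,4-diol (cis-diol)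
Conditions: Bu4NF, THF, 0 °C → rt
Reagents that add atoms: none
Why: Fluoride-mediated desilylation of the secondary silyl ether; no stereocentre is touched.

Step 3
Reactants: 4 (1R,4R)-1-(propan-2-yl)cyclopent-2-ene-1,4-diol
Product: 5 (R)-4-hydroxy-4-(propan-2-yl)cyclopent-2-en-1-one
Conditions: MnO2, CH2Cl2, rt
Reagents that add atoms: none
Why: Allylic oxidation by MnO2 takes only the secondary allylic alcohol and leaves the tertiary carbinol, whose configuration is carried through unchanged.

Step 4
Reactants: 5 (R)-4-hydroxy-4-(propan-2-yl)cyclopent-2-en-1-one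
Product: 6 (R)-4-hydroxy-2-iodo-4-(propan-2-yl)cyclopent-2-en-1-one
Conditions: I2, pyridine, CH2Cl2, 0 °C → rt
Reagents that add atoms: iodine, II
Why: α-Iodination of the enone by pyridine addition, iodination of the enolate and elimination (Baylis–Hillman-type mechanism) places iodine on C1 without touching the carbinol centre.

Step 5
Reactants: 6 (R)-4-hydroxy-2-iodo-4-(propan-2-yl)cyclopent-2-en-1-one; 7 tetramethylstannane
Product: 8 (R)-4-hydroxy-2-methyl-4-(propan-2-yl)cyclopent-2-en-1-one
Conditions: Me4Sn, Pd2(dba)3 (cat.), AsPh3, CuI, NMP, 60 °C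
Reagents that add atoms: tetramethylstannane 7, C[Sn](C)(C)C
Why: Stille cross-coupling of the α-iodoenone transfers methyl under neutral conditions, which avoids base-induced retro-aldol opening (and racemisation) of the γ-hydroxy enone.

Step 6
Reactants: 8 (R)-4-hydroxy-2-methyl-4-(propan-2-yl)cyclopent-2-en-1-one; 9 vinylmagnesium bromide; 10 2-(iodomethyl)-4,4,5,5-tetramethyl-1,3,2-dioxaborolane
Product: 13 (2R,3R,4R)-3-ethenyl-4-hydroxy-2-methyl-4-(propan-2-yl)-2-[(4,4,5,5-tetramethyl-1,3,2-dioxaborolan-2-yl)methyl]cyclopentan-1-one, via bromomagnesium alkoxide 11 (not isolated), via bromomagnesium enolate 12 (not isolated)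
Conditions: CH2=CHMgBr (2.2 equiv), THF, −78 → −20 °C; then ICH2Bpin, DMPU, −20 °C → rt; then H2O
Reagents that add atoms: vinylmagnesium bromide 9, C=C[Mg]Br; 2-(iodomethyl)-4,4,5,5-tetramethyl-1,3,2-dioxaborolane 10, ICB1OC(C)(C)C(C)(C)O1
Why: Ligand-assisted 1,4-addition, in which the C4 magnesium alkoxide binds the second equivalent of Grignard reagent and delivers vinyl to C5 on the oxygen-bearing face (cis to O, trans to isopropyl), is followed by C-alkylation of the enolate at C1 on the face opposite the new vinyl group (enolate alkylation), which sets the quaternary centre with CH2B trans to vinyl.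

Step 7
Reactants: 13 (2R,3R,4R)-3-ethenyl-4-hydroxy-2-methyl-4-(propan-2-yl)-2-[(4,4,5,5-tetramethyl-1,3,2-dioxaborolan-2-yl)methyl]cyclopentan-1-one
Product: 15 (1R,3S,4R,5R)-5-ethenyl-4-methyl-1-(propan-2-yl)-4-[(4,4,5,5-tetramethyl-1,3,2-dioxaborolan-2-yl)methyl]cyclopentane-1,3-diol, via alkoxyborohydride 14 (not isolated)
Conditions: Me4NBH(OAc)3, MeCN/AcOH, −30 → 0 °C
Reagents that add atoms: none
Why: Evans–Saksena reduction, in which the borohydride bound to the tertiary C4 oxygen delivers hydride to the β face of the C2 ketone, should give the 1,3-anti diol with C2–OH α and cis to CH2B.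

Step 8
Reactants: 15 (1R,3S,4R,5R)-5-ethenyl-4-methyl-1-(propan-2-yl)-4-[(4,4,5,5-tetramethyl-1,3,2-dioxaborolan-2-yl)methyl]cyclopentane-1,3-diol
Product: 17 {[(1R,2R,3R,5S)-2-formyl-3,5-dihydroxy-1-methyl-3-(propan-2-yl)cyclopentyl]methyl}boronic acid (in equilibrium with its cyclic hemiester through O2), via vicinal diol 16 (not isolated)
Conditions: OsO4 (cat.), NaIO4, NH4OAc, acetone/H2O, rt
Reagents that add atoms: sodium periodate, [Na+].[O-]I(=O)(=O)=O; water, O
Why: Lemieux–Johnson cleavage turns the vinyl group into the C6 aldehyde, and periodate also destroys the pinacol released by hydrolysis and so frees the boronic acid; no stereocentre is formed and C5 keeps its more stable trans arrangement.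

Step 9
Reactants: 18 methacrolein; 19 4-methylbenzenesulfonohydrazide
Product: 20 (E)-4-methyl-N'-(2-methylprop-2-en-1-ylidene)benzenesulfonohydrazide (methacrolein tosylhydrazone)
Conditions: MeOH, 0 °C → rt
Reagents that add atoms: 4-methylbenzenesulfonohydrazide 19, Cc1ccc(cc1)S(=O)(=O)NN
Why: Hydrazone formation at low temperature should outpace conjugate addition to the enal.

Step 10
Reactants: 17 {[(1R,2R,3R,5S)-2-formyl-3,5-dihydroxy-1-methyl-3-(propan-2-yl)cyclopentyl]methyl}boronic acid; 20 methacrolein tosylhydrazone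
Product: 24 (1R,2S,4R,5S,6S)-dauc-8-ene-2,4,6-triol (trans-fused; 2-OH and 6-OH α, 4-OH β), via sodium tosylhydrazonide 21 (not isolated), via diazoalkene 22 (not isolated), via allylboronic acid 23 (not isolated)
Conditions: 20, NaH, THF, 0 °C; then 17, BnEt3NCl (cat.), 1,4-dioxane, 45 °C, 0.005 M; then H2O
Reagents that add atoms: methacrolein tosylhydrazone 20, Cc1ccc(cc1)S(=O)(=O)N/N=C/C(C)=C
Why: Proposed new method: Bamford–Stevens loss of sulfinate from 21 gives diazoalkene 22, whose diazo carbon (C9) adds to boron of 17; C10 then migrates from boron to C9 with loss of N2 (bond C9–C10) to give the α-branched allylboronic acid 23, and its γ-carbon C7 adds to the C6 aldehyde with allyl transposition (bond C6–C7), leaving the alkene at C8=C9. The closest known reaction type is the metal-free three-component coupling of vinyl diazoalkanes, boronic acids and aldehydes (diazo–boronic acid homologation followed by allylboration), used here with boron and aldehyde in one molecule so that it becomes a (4+3) annulation. The seven-membered ring closes by intramolecular allylboration through a boat-shaped six-membered B–O=C–C–C=C array bridged by C10–C1–C5 (a bicyclo[3.2.2] transition state), which can only give the cis ring alkene. The new C6 stereocentre is set by this bridged transition state, because the O–B bridge has to span the α face away from the axial C1 methyl, which places the C6 oxygen α (6S). The step needs the diazoalkane to attack boron rather than the aldehyde or the hydroxyls (boronic acids are known to capture non-stabilised diazoalkanes readily), and γ-selective allyl transfer without a prior 1,3-boron shift (the alternative C6–C9 closure would give a strained trans-fused bicyclo[3.3.0]octane). Ring closure must also outpace intermolecular allylation, which high dilution and slow release of the diazoalkane should secure.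

Step 11
Reactants: 24 (1R,2S,4R,5S,6S)-dauc-8-ene-2,4,6-triol; 25 angelic acid [(Z)-2-methylbut-2-enoic acid]
Product: 27 (1R,2S,4R,5S,6S)-4-hydroxydauc-8-ene-2,6-diyl bis[(2Z)-2-methylbut-2-enoate] (target), via mixed anhydride 26 (not isolated)
Conditions: 25, 2,4,6-trichlorobenzoyl chloride, Et3N, toluene, rt; then 24, toluene, 80 °C
Reagents that add atoms: angelic acid 25, C/C=C(/C)C(=O)O
Why: Yamaguchi esterification through the mixed anhydride should acylate the two secondary hydroxyls while the tertiary C4 hydroxyl stays free, and leaving out a nucleophilic catalyst should preserve the Z (angeloyl) geometry.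

**Compound list**

1 | (R)-4-[(tert-butyldimethylsilyl)oxy]cyclopent-2-en-1-one | O=C1C=C[C@H](O[Si](C)(C)C(C)(C)C)C1 | starting material
2 | isopropylmagnesium chloride | CC(C)[Mg]Cl | starting material
3 | (1R,4R)-4-[(tert-butyldimethylsilyl)oxy]-1-(propan-2-yl)cyclopent-2-en-1-ol | CC(C)[C@@]1(O)C=C[C@H](O[Si](C)(C)C(C)(C)C)C1 | intermediate
4 | (1R,4R)-1-(propan-2-yl)cyclopent-2-ene-1,4-diol | CC(C)[C@@]1(O)C=C[C@H](O)C1 | intermediate
5 | (R)-4-hydroxy-4-(propan-2-yl)cyclopent-2-en-1-one | CC(C)[C@@]1(O)C=CC(=O)C1 | intermediate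
6 | (R)-4-hydroxy-2-iodo-4-(propan-2-yl)cyclopent-2-en-1-one | CC(C)[C@@]1(O)C=C(I)C(=O)C1 | intermediate
7 | tetramethylstannane | C[Sn](C)(C)C | starting material
8 | (R)-4-hydroxy-2-methyl-4-(propan-2-yl)cyclopent-2-en-1-one | CC(C)[C@@]1(O)C=C(C)C(=O)C1 | intermediate
9 | vinylmagnesium bromide | C=C[Mg]Br | starting material
10 | 2-(iodomethyl)-4,4,5,5-tetramethyl-1,3,2-dioxaborolane | ICB1OC(C)(C)C(C)(C)O1 | starting material
11 | bromomagnesium alkoxide of 8 | CC(C)[C@@]1(O[Mg]Br)C=C(C)C(=O)C1 | intermediate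
12 | bis(bromomagnesium) enolate–alkoxide after vinyl addition (vinyl cis to the C4 oxygen) | CC1=C(O[Mg]Br)C[C@@](O[Mg]Br)(C(C)C)[C@@H]1C=C | intermediate
13 | (2R,3R,4R)-3-ethenyl-4-hydroxy-2-methyl-4-(propan-2-yl)-2-[(4,4,5,5-tetramethyl-1,3,2-dioxaborolan-2-yl)methyl]cyclopentan-1-one | C[C@]1(CB2OC(C)(C)C(C)(C)O2)C(=O)C[C@@](O)(C(C)C)[C@@H]1C=C | intermediate
14 | tetramethylammonium diacetoxy(hydrido)borate ester of the C4 hydroxyl of 13 | C[C@]1(CB2OC(C)(C)C(C)(C)O2)C(=O)C[C@@](O[BH-](OC(C)=O)OC(C)=O)(C(C)C)[C@@H]1C=C.C[N+](C)(C)C | intermediate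
15 | (1R,3S,4R,5R)-5-ethenyl-4-methyl-1-(propan-2-yl)-4-[(4,4,5,5-tetramethyl-1,3,2-dioxaborolan-2-yl)methyl]cyclopentane-1,3-diol | C[C@]1(CB2OC(C)(C)C(C)(C)O2)[C@@H](O)C[C@@](O)(C(C)C)[C@@H]1C=C | intermediate
16 | 1,2-diol from dihydroxylation of the vinyl group of 15 (both epimers at the new carbinol) | C[C@]1(CB2OC(C)(C)C(C)(C)O2)[C@@H](O)C[C@@](O)(C(C)C)[C@@H]1C(O)CO | intermediate
17 | {[(1R,2R,3R,5S)-2-formyl-3,5-dihydroxy-1-methyl-3-(propan-2-yl)cyclopentyl]methyl}boronic acid | C[C@]1(CB(O)O)[C@@H](O)C[C@@](O)(C(C)C)[C@@H]1C=O | intermediate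
18 | methacrolein | C=C(C)C=O | starting material
19 | 4-methylbenzenesulfonohydrazide | Cc1ccc(cc1)S(=O)(=O)NN | starting material
20 | (E)-4-methyl-N'-(2-methylprop-2-en-1-ylidene)benzenesulfonohydrazide | Cc1ccc(cc1)S(=O)(=O)N/N=C/C(C)=C | intermediate
21 | sodium salt of 20 | Cc1ccc(cc1)S(=O)(=O)[N-]/N=C/C(C)=C.[Na+] | intermediate
22 | 3-diazo-2-methylprop-1-ene | C=C(C)C=[N+]=[N-] | intermediate
23 | {1-[(1R,2R,3R,5S)-2-formyl-3,5-dihydroxy-1-methyl-3-(propan-2-yl)cyclopentyl]-3-methylbut-3-en-2-yl}boronic acid (both epimers at the boron-bearing carbon) | C[C@]1(CC(B(O)O)C(C)=C)[C@@H](O)C[C@@](O)(C(C)C)[C@@H]1C=O | intermediate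
24 | (1R,2S,4R,5S,6S)-dauc-8-ene-2,4,6-triol | O[C@H]1CC(C)=CC[C@@]2(C)[C@@H](O)C[C@@](O)(C(C)C)[C@H]12 | intermediate
25 | angelic acid, (Z)-2-methylbut-2-enoic acid | C/C=C(/C)C(=O)O | starting material
26 | angelic 2,4,6-trichlorobenzoic anhydride | C/C=C(/C)C(=O)OC(=O)c1c(Cl)cc(Cl)cc1Cl | intermediate
27 | (1R,2S,4R,5S,6S)-4-hydroxydauc-8-ene-2,6-diyl bis[(2Z)-2-methylbut-2-enoate] | C/C=C(/C)C(=O)O[C@H]1CC(C)=CC[C@@]2(C)[C@@H](OC(=O)/C(C)=C\C)C[C@@](O)(C(C)C)[C@H]12 | target

**Step count and risks**

Total step count: 11. Longest linear sequence: 10 steps (steps 1–8, 10 and 11, from 1 to 27).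

The three steps most likely to fail:

1. Step 10 (Proposed new method). Ring closure of the allylboronic acid may be outrun by protodeboronation or intermolecular allylation, because only the epimer with boron on the α side of the boron-bearing carbon can bridge to the aldehyde. The fallback uses two known reactions and sets out from 17. Allylboration of the aldehyde with racemic 2-(1-chloro-2-methylprop-2-en-1-yl)-4,4,5,5-tetramethyl-1,3,2-dioxaborolane (α-chloroallylboration, CH2Cl2, rt) should give the (Z)-chloroalkenyl alcohol F1, in which the C6–C7 bond is made first. An intramolecular B-alkyl Suzuki–Miyaura coupling of the alkylboronic acid with the vinyl chloride (Pd(OAc)2, 2-dicyclohexylphosphino-2',6'-diisopropoxybiphenyl, K3PO4, toluene/H2O, 80 °C) then makes C9–C10 and returns to the route at 24.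

2. Step 6. Site and face control in the alkoxide-directed Grignard delivery may be lost (1,2-addition, or attack trans to oxygen), and the hindered magnesium enolate may undergo proton transfer instead of C-alkylation. The fallback moves the stereocontrol to a secondary silyl ether and sets out from 1.
   - α-Iodination (I2, pyridine) gives the iodoenone F2, and Stille methylation (Me4Sn, Pd2(dba)3, AsPh3, CuI) gives the 2-methyl enone F3.
   - Copper-mediated vinyl addition trans to the silyl ether (CH2=CHMgBr, CuBr·SMe2, Me3SiCl), regeneration of the lithium enolate (MeLi) and alkylation with 10 give the boryl ketone F4.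
   - NaBH4 reduction from the face away from the silyl ether and CH2B gives the alcohol F5.
   - NaIO4 in aqueous HCl/THF removes the silyl group and the pinacol and gives the oxaborolane diol F6, in which boron masks the C2 hydroxyl.
   - Dess–Martin oxidation gives the oxaborolane ketone F7.
   - Addition of iPrMgCl/LaCl3·2LiCl trans to the vinyl group gives the tertiary carbinol F8.
   - Lemieux–Johnson cleavage (OsO4, NaIO4) returns to the route at 17.

3. Step 11. Acylation of the neopentylic C2 hydroxyl may stay incomplete, and forcing conditions may isomerise the angeloyl group from Z to E (tigloyl). The fallback builds the Z-alkene on the ester and sets out from 24. Esterification of both secondary hydroxyls with 2-[bis(2,2,2-trifluoroethoxy)phosphoryl]propanoic acid (DCC, 4-dimethylaminopyridine, CH2Cl2) gives the bis(phosphonopropionate) F9. Z-selective Still–Gennari olefination with acetaldehyde (KN(SiMe3)2, 18-crown-6, THF, −78 °C) returns to the route at 27.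

Further compounds
F1 | step 10 | {[(1R,2S,3R,5S)-2-[(1S,3Z)-4-chloro-1-hydroxy-3-methylbut-3-en-1-yl]-3,5-dihydroxy-1-methyl-3-(propan-2-yl)cyclopentyl]methyl}boronic acid | C[C@]1(CB(O)O)[C@@H](O)C[C@@](O)(C(C)C)[C@@H]1[C@@H](O)C/C(C)=C\Cl
F2 | step 6 | (R)-4-[(tert-butyldimethylsilyl)oxy]-2-iodocyclopent-2-en-1-one | O=C1C(I)=C[C@H](O[Si](C)(C)C(C)(C)C)C1
F3 | step 6 | (R)-4-[(tert-butyldimethylsilyl)oxy]-2-methylcyclopent-2-en-1-one | O=C1C(C)=C[C@H](O[Si](C)(C)C(C)(C)C)C1
F4 | step 6 | (2R,3R,4R)-4-[(tert-butyldimethylsilyl)oxy]-3-ethenyl-2-methyl-2-[(4,4,5,5-tetramethyl-1,3,2-dioxaborolan-2-yl)methyl]cyclopentan-1-one | C[C@]1(CB2OC(C)(C)C(C)(C)O2)C(=O)C[C@@H](O[Si](C)(C)C(C)(C)C)[C@@H]1C=C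
F5 | step 6 | (1S,2R,3R,4R)-4-[(tert-butyldimethylsilyl)oxy]-3-ethenyl-2-methyl-2-[(4,4,5,5-tetramethyl-1,3,2-dioxaborolan-2-yl)methyl]cyclopentan-1-ol | C[C@]1(CB2OC(C)(C)C(C)(C)O2)[C@@H](O)C[C@@H](O[Si](C)(C)C(C)(C)C)[C@@H]1C=C
F6 | step 6 | cyclic boronic hemiester (1,2-oxaborolan-2-ol fused to the cyclopentane through C1 and C2) with free secondary C4 hydroxyl and C5 vinyl group | C[C@]12CB(O)O[C@H]1C[C@@H](O)[C@@H]2C=C
F7 | step 6 | C4 ketone of the cyclic boronic hemiester F6 | C[C@]12CB(O)O[C@H]1CC(=O)[C@@H]2C=C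
F8 | step 6 | cyclic boronic hemiester with the C4 isopropyl carbinol (pinacol-free form of 15) | C[C@]12CB(O)O[C@H]1C[C@@](O)(C(C)C)[C@@H]2C=C
F9 | step 11 | (1R,2S,4R,5S,6S)-4-hydroxydauc-8-ene-2,6-diyl bis{2-[bis(2,2,2-trifluoroethoxy)phosphoryl]propanoate} | CC(C(=O)O[C@H]1CC(C)=CC[C@@]2(C)[C@@H](OC(=O)C(C)P(=O)(OCC(F)(F)F)OCC(F)(F)F)C[C@@](O)(C(C)C)[C@H]12)P(=O)(OCC(F)(F)F)OCC(F)(F)F
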